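(All constants belong to no real substance; no experiment stands behind them.)

You are about to time a reaction on a small charge: 0.1 mol% of catalyst, beside a neighbour that looks nearly the same but holds 0.04 mol%.

substrate 0.30 M; solid reagent 0.950 equiv; catalyst 0.1 mol%; time 2.5 d

- amount of product at 2.5 d, in percent of the substrate charged
- concentration of partner in solution at 6.0 h, in percent of saturation
- the change that raises the amount of product at 2.5 d, in percent of the substrate charged most ("none" if none brings more than 2 percentage points) (zeta / beta / theta / none)
- amount of product at 2.5 d, in percent of the substrate charged, after theta

- zeta: doubling the dissolution coefficient of step 3, all else as stated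
- beta: doubling the amount of catalyst, all else as stated
- theta: doubling the solubility in step 3, all else as stated

- as a solid, counted per litre of solution: solid reagent
- at the start none of the solid reagent is in solution
- run time (flask): 2.5 d

    substrate + catalyst ⇌ catalyst + intermediate (K1 = 2.0, k1 = 210 M⁻¹ h⁻¹)
    partner + catalyst + intermediate → catalyst + product (k2 = 3300 M⁻² h⁻¹)
    solid reagent ⇌ partner, rate k3*(cs3 - [partner]) while solid is left; crystals form when [partner] > cs3 (cs3 = 0.21 M, k3 = 1.1 h⁻¹)

My own reckoning rests on one count. Catalyst stands as a factor in the first and second steps but not in the dissolving, so catalyst and time act as their product once dissolving is out of the way. Your run lasts 5.45 pseudo-first-order half-lives of substrate, each 0.46 d by the forward first step as charged. Call that number, run time over forward half-life, the catalyst clock. Dissolving has a half-life of 0.630 h, far shorter than the chemical one, so I expect zeta and theta to move the product little, and I back beta, which doubles the clock.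

Both flasks share the limiting reagent, the solid reagent, and its ceiling of 95.0% product. But the neighbour's clock reads 2.18 in the same time, less than this flask's. So I expect it to end where this flask stands at 1.00 d, further below the ceiling. My hand goes no further than that.

The forecast gives 83% (81% to 85%), 95.5% of saturation, beta as best and 83.7% after theta, saying “Beta doubles the chemical clock”.

The simulation gives 83.8%, 95.8% of saturation, beta as best with a gain of 7.8 percentage points against 0.014 points for zeta and 0.065 points for theta, and 83.8% after theta.

Read your flask by the clock. The neighbour, at 2.18, ended with 58.5% product, between this flask's 12.9% at 0.250 d and 66.1% at 1.25 d, and its equivalent time of 1.00 d lies between those two times. This flask, at 5.45, has not come to rest: it holds 83.8% product, 7.4% substrate and 8.78% intermediate. Ten times the time puts the clock at 54.5 and adds 11 points to this flask's product, which reaches 95.0% against the ceiling of 95.0%, with 1.67% substrate and 3.34% intermediate remaining.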